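**Retrosynthetic overview**
- Euchrenone a16 (19) comes from its 5,7-bis(triisopropylsilyl) ether 18 by desilylation.
- 18 is cut at C2–C3 of ring C. The strategy rests on C2 being a benzylic carbon bonded to O1 and lying six atoms from C3 (C3–C4–C4a–C8a–O1–C2), so an O1–CH2–aryl ether and a diazo carbon on the C4 carbonyl (diazoketone 17) can be joined by carbenoid insertion into a C2–H bond.
- 17 comes from methyl ketone 15 by diazo transfer, and 15 from phenol 14 and benzylic alcohol 6 by forming the O1–CH2 ether bond.
- 14 comes from 2,4,6-trihydroxyacetophenone (bis-silylation, O-allylation, Claisen rearrangement, cross-metathesis); 6 comes from 4-bromophenol and isoprene.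
- Ring order: ring A is bought, the dimethylchroman ring is formed first (step 1), and ring C is closed last (step 9), which also sets C2.

Key step: step 9

Rh2(PTTL)4, dirhodium tetrakis[N-phthaloyl-tert-leucinate], is used as the enantiomer that delivers the (2S) product.

**Route**

Step 1
Reactants: 1 4-bromophenol; 2 isoprene
Product: 4 6-bromo-2,2-dimethylchroman, via 4-bromo-2-prenylphenol 3 (not isolated)
Conditions: isoprene (slow addition), 85% H3PO4, xylene, 30–35 °C
Reagents that add atoms: none
Why: Acid-catalysed phenol–isoprene annulation: Friedel–Crafts prenylation ortho to the hydroxyl (the para position is blocked by bromine) is followed by Markovnikov addition of the phenol oxygen to the protonated alkene, which closes the dimethylchroman ring.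

Step 2
Reactants: 4 6-bromo-2,2-dimethylchroman
Product: 6 (2,2-dimethylchroman-6-yl)methanol, via chromanyllithium 5 (not isolated)
Conditions: n-BuLi, THF, −78 °C; dry paraformaldehyde, −78 °C to rt; H2O
Reagents that add atoms: paraformaldehyde (as formaldehyde), C=O
Why: Bromine–lithium exchange followed by addition of the aryllithium to formaldehyde should give the primary benzylic alcohol directly.

Step 3
Reactants: 7 2,4,6-trihydroxyacetophenone (monohydrate dried beforehand)
Product: 8 1-[2-hydroxy-4,6-bis(triisopropylsilyloxy)phenyl]ethanone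
Conditions: TIPSCl (2.1 equiv), imidazole, DMF, 0 °C to rt
Reagents that add atoms: triisopropylsilyl chloride, CC(C)[Si](Cl)(C(C)C)C(C)C
Why: Phenol silylation should stop at the bis-silyl ether, because once the para and one ortho hydroxyl have reacted the last hydroxyl is locked in a strong hydrogen bond to the acetyl carbonyl and is shielded from the bulky silyl chloride.

Step 4
Reactants: 8 1-[2-hydroxy-4,6-bis(triisopropylsilyloxy)phenyl]ethanone; 9 allyl alcohol
Product: 10 1-[2-(allyloxy)-4,6-bis(triisopropylsilyloxy)phenyl]ethanone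
Conditions: PPh3, DIAD, THF, 0 °C to rt
Reagents that add atoms: none
Why: Mitsunobu etherification of the acidic ortho-acyl phenol with a primary allylic alcohol proceeds under neutral conditions, which spare the aryl silyl ethers that a carbonate-mediated alkylation might cleave.

Step 5
Reactants: 10 1-[2-(allyloxy)-4,6-bis(triisopropylsilyloxy)phenyl]ethanone
Product: 12 1-[3-allyl-2-hydroxy-4,6-bis(triisopropylsilyloxy)phenyl]ethanone, via ortho-dienone 11 (not isolated)
Conditions: PhNEt2, 190 °C, sealed tube
Reagents that add atoms: none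
Why: Aromatic Claisen rearrangement: the [3,3]-sigmatropic shift can only go to the free ortho carbon (the other ortho carbon carries the acetyl group), and the resulting dienone tautomerises to the hydrogen-bonded phenol.

Step 6
Reactants: 12 1-[3-allyl-2-hydroxy-4,6-bis(triisopropylsilyloxy)phenyl]ethanone; 13 2-methyl-2-butene
Product: 14 1-[2-hydroxy-3-(3-methylbut-2-en-1-yl)-4,6-bis(triisopropylsilyloxy)phenyl]ethanone
Conditions: second-generation Grubbs catalyst RuCl2(=CHPh)(H2IMes)(PCy3) (3 mol %), 2-methyl-2-butene/CH2Cl2, 35 °C, sealed vessel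
Reagents that add atoms: none
Why: Olefin cross-metathesis of an aryl-allyl group with excess 2-methyl-2-butene is a standard way to make an aryl-prenyl group; the hydrogen-bonded phenol and the silyl ethers are tolerated and propene leaves as a gas.

Step 7
Reactants: 14 1-[2-hydroxy-3-(3-methylbut-2-en-1-yl)-4,6-bis(triisopropylsilyloxy)phenyl]ethanone; 6 (2,2-dimethylchroman-6-yl)methanol
Product: 15 1-{2-[(2,2-dimethylchroman-6-yl)methoxy]-3-(3-methylbut-2-en-1-yl)-4,6-bis(triisopropylsilyloxy)phenyl}ethanone
Conditions: PPh3, DIAD, THF (concentrated), 0 °C to rt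
Reagents that add atoms: none
Why: Mitsunobu etherification: the ortho-acyl phenol is acidic enough to act as pronucleophile and the primary para-alkoxybenzylic alcohol is readily activated as its alkoxyphosphonium ion, so the ether should form without base and without handling a labile para-alkoxybenzyl halide.

Step 8
Reactants: 15 1-{2-[(2,2-dimethylchroman-6-yl)methoxy]-3-(3-methylbut-2-en-1-yl)-4,6-bis(triisopropylsilyloxy)phenyl}ethanone
Product: 17 2-diazo-1-{2-[(2,2-dimethylchroman-6-yl)methoxy]-3-(3-methylbut-2-en-1-yl)-4,6-bis(triisopropylsilyloxy)phenyl}ethanone, via trifluoroacetyl diketone 16 (not isolated)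
Conditions: LiN(SiMe3)2, THF, −78 °C; CF3CO2CH2CF3, −78 °C; dilute HCl work-up; crude diketone then MsN3, Et3N, H2O (1 equiv), MeCN, rt
Reagents that add atoms: 2,2,2-trifluoroethyl trifluoroacetate, O=C(OCC(F)(F)F)C(F)(F)F (the trifluoroacetyl group of 16); methanesulfonyl azide, CS(=O)(=O)N=[N+]=[N-] (the two diazo nitrogens of 17)
Why: Detrifluoroacetylative diazo transfer (Danheiser procedure): the kinetic lithium enolate of the methyl ketone is acylated at the unhindered terminal carbon, and the activated 1,3-diketone takes the diazo group from the sulfonyl azide with loss of the trifluoroacetyl group as N-mesyltrifluoroacetamide, so that no hindered 2,6-disubstituted acid chloride or anhydride has to be made.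

Step 9
Reactants: 17 2-diazo-1-{2-[(2,2-dimethylchroman-6-yl)methoxy]-3-(3-methylbut-2-en-1-yl)-4,6-bis(triisopropylsilyloxy)phenyl}ethanone
Product: 18 (2S)-2-(2,2-dimethylchroman-6-yl)-8-(3-methylbut-2-en-1-yl)-5,7-bis(triisopropylsilyloxy)chroman-4-one
Conditions: Rh2(PTTL)4 (2 mol %, the enantiomer that gives 2S), CH2Cl2, 4 Å molecular sieves, 0 °C, slow addition of 17
Reagents that add atoms: none
Why: Rh2(PTTL)4 expels N2 from 17 to give an electrophilic rhodium carbenoid at C3, which inserts by a concerted, asynchronous three-centre transition state into one of the two enantiotopic C–H bonds of the O1–CH2–aryl group and so forms the C2–C3 bond. The closest known reaction type is the intramolecular C–H insertion of ortho-alkoxyaryl diazoketones to chroman-4-ones under catalysis by carboxylate dimers of divalent rhodium, including chiral carboxylates. Ring C closes as a 1,6-insertion through a six-membered cyclic transition state (C3, C4, C4a, C8a, O1, C2), because the atom at the usual five-ring distance is O1, which carries no hydrogen. C2 is set by the catalyst alone: the chiral pocket of the four N-phthaloyl-tert-leucinate ligands decides which enantiotopic benzylic hydrogen is replaced. The step needs site selectivity for this C–H bond over oxonium ylide formation at O1 with 1,2-benzyl shift, over the silyl ethers and over the prenyl alkene: the C–H bond is doubly activated by O1 and the para-alkoxyaryl ring, ylide formation at the weakly basic, doubly flanked aryl ether oxygen is reversible, the silyl ethers have no C–H alpha to oxygen, and the prenyl alkene is meta to the carbenoid arm and cannot reach it within the molecule. Slow addition at low temperature keeps carbene dimerisation down.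

Step 10
Reactants: 18 (2S)-2-(2,2-dimethylchroman-6-yl)-8-(3-methylbut-2-en-1-yl)-5,7-bis(triisopropylsilyloxy)chroman-4-one
Product: 19 euchrenone a16, (2S)-2-(2,2-dimethylchroman-6-yl)-5,7-dihydroxy-8-(3-methylbut-2-en-1-yl)chroman-4-one
Conditions: TBAF, AcOH (1:1, 2.5 equiv each), THF, 0 °C
Reagents that add atoms: none
Why: Fluoride cleaves both aryl silyl ethers, and the acetic acid buffer keeps the medium non-basic so that ring C should not open to the chalcone by retro-oxa-Michael reaction, which would racemise C2.

**Compound list**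

1 | 4-bromophenol | Oc1ccc(Br)cc1 | starting material
2 | isoprene | C=CC(C)=C | starting material
3 | 4-bromo-2-(3-methylbut-2-en-1-yl)phenol | CC(C)=CCc1cc(Br)ccc1O | intermediate (not isolated)
4 | 6-bromo-2,2-dimethylchroman | CC1(C)CCc2cc(Br)ccc2O1 | intermediate
5 | (2,2-dimethylchroman-6-yl)lithium | [Li]c1ccc2c(c1)CCC(C)(C)O2 | intermediate (not isolated)
6 | (2,2-dimethylchroman-6-yl)methanol | OCc1ccc2c(c1)CCC(C)(C)O2 | intermediate
7 | 2,4,6-trihydroxyacetophenone | CC(=O)c1c(O)cc(O)cc1O | starting material
8 | 1-[2-hydroxy-4,6-bis(triisopropylsilyloxy)phenyl]ethanone | CC(=O)c1c(O)cc(O[Si](C(C)C)(C(C)C)C(C)C)cc1O[Si](C(C)C)(C(C)C)C(C)C | intermediate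
9 | allyl alcohol | C=CCO | starting material
10 | 1-[2-(allyloxy)-4,6-bis(triisopropylsilyloxy)phenyl]ethanone | CC(=O)c1c(OCC=C)cc(O[Si](C(C)C)(C(C)C)C(C)C)cc1O[Si](C(C)C)(C(C)C)C(C)C | intermediate
11 | 2-acetyl-6-allyl-3,5-bis(triisopropylsilyloxy)cyclohexa-2,4-dien-1-one (ortho-dienone, racemic at C6) | CC(=O)C1=C(O[Si](C(C)C)(C(C)C)C(C)C)C=C(O[Si](C(C)C)(C(C)C)C(C)C)C(CC=C)C1=O | intermediate (not isolated)
12 | 1-[3-allyl-2-hydroxy-4,6-bis(triisopropylsilyloxy)phenyl]ethanone | CC(=O)c1c(O)c(CC=C)c(O[Si](C(C)C)(C(C)C)C(C)C)cc1O[Si](C(C)C)(C(C)C)C(C)C | intermediate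
13 | 2-methyl-2-butene | CC=C(C)C | starting material
14 | 1-[2-hydroxy-3-(3-methylbut-2-en-1-yl)-4,6-bis(triisopropylsilyloxy)phenyl]ethanone | CC(=O)c1c(O)c(CC=C(C)C)c(O[Si](C(C)C)(C(C)C)C(C)C)cc1O[Si](C(C)C)(C(C)C)C(C)C | intermediate
15 | 1-{2-[(2,2-dimethylchroman-6-yl)methoxy]-3-(3-methylbut-2-en-1-yl)-4,6-bis(triisopropylsilyloxy)phenyl}ethanone | CC(=O)c1c(OCc2ccc3c(c2)CCC(C)(C)O3)c(CC=C(C)C)c(O[Si](C(C)C)(C(C)C)C(C)C)cc1O[Si](C(C)C)(C(C)C)C(C)C | intermediate
16 | 1-{2-[(2,2-dimethylchroman-6-yl)methoxy]-3-(3-methylbut-2-en-1-yl)-4,6-bis(triisopropylsilyloxy)phenyl}-4,4,4-trifluorobutane-1,3-dione | O=C(CC(=O)C(F)(F)F)c1c(OCc2ccc3c(c2)CCC(C)(C)O3)c(CC=C(C)C)c(O[Si](C(C)C)(C(C)C)C(C)C)cc1O[Si](C(C)C)(C(C)C)C(C)C | intermediate (not isolated)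
17 | 2-diazo-1-{2-[(2,2-dimethylchroman-6-yl)methoxy]-3-(3-methylbut-2-en-1-yl)-4,6-bis(triisopropylsilyloxy)phenyl}ethanone | CC(C)=CCc1c(O[Si](C(C)C)(C(C)C)C(C)C)cc(O[Si](C(C)C)(C(C)C)C(C)C)c(C(=O)C=[N+]=[N-])c1OCc1ccc2c(c1)CCC(C)(C)O2 | intermediate (key-step precursor)
18 | (2S)-2-(2,2-dimethylchroman-6-yl)-8-(3-methylbut-2-en-1-yl)-5,7-bis(triisopropylsilyloxy)chroman-4-one | CC(C)=CCc1c(O[Si](C(C)C)(C(C)C)C(C)C)cc(O[Si](C(C)C)(C(C)C)C(C)C)c2c1O[C@H](c1ccc3c(c1)CCC(C)(C)O3)CC2=O | intermediate (key-step product)
19 | euchrenone a16 | CC(C)=CCc1c(O)cc(O)c2c1O[C@H](c1ccc3c(c1)CCC(C)(C)O3)CC2=O | target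

**Step count**

Total: 10 steps. Longest linear sequence: 8 steps (steps 3 to 10, from 2,4,6-trihydroxyacetophenone); the chroman branch (steps 1 and 2) joins at step 7.

**Steps most likely to fail**

1. Step 9. The carbenoid may be diverted into a five-membered oxonium ylide at O1 followed by 1,2-shift of the electron-rich benzyl group, or the two enantiotopic benzylic hydrogens may be poorly discriminated, giving low enantiomeric purity. The fallback sets out from phenol 14 and bromide 4 and comes back to the route at 18; it builds ring C first and sets C2 afterwards. Phenol 14 would be heated with N,N-dimethylformamide dimethyl acetal (toluene, 90 °C) to give the enaminone (E)-3-(dimethylamino)-1-[2-hydroxy-3-(3-methylbut-2-en-1-yl)-4,6-bis(triisopropylsilyloxy)phenyl]prop-2-en-1-one F1. This should close with loss of dimethylamine (Me3SiCl, CH2Cl2, rt) to 8-(3-methylbut-2-en-1-yl)-5,7-bis(triisopropylsilyloxy)-4H-chromen-4-one F2. Bromide 4 would be converted by n-BuLi, then B(OiPr)3, then dilute HCl into (2,2-dimethylchroman-6-yl)boronic acid F3. Asymmetric 1,4-addition of F3 to F2 with [RhOH(cod)]2 and an electron-poor chiral bisphosphine (MeO-F12-BIPHEP, the antipode chosen for the 2S product) in toluene/H2O should then give 18, which goes on to step 10.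

2. Step 8. Trifluoroacetylation of the enolate next to the doubly ortho-substituted ring may be incomplete, or the strong base may cause loss or migration of the ortho silyl ether. The fallback sets out from ketone 15 and comes back at 17; it replaces enolate chemistry by a neutral condensation. Ketone 15 would be heated with N,N-dimethylformamide dimethyl acetal (neat, 110 °C) to give the enaminone (E)-3-(dimethylamino)-1-{2-[(2,2-dimethylchroman-6-yl)methoxy]-3-(3-methylbut-2-en-1-yl)-4,6-bis(triisopropylsilyloxy)phenyl}prop-2-en-1-one F4. Treatment of F4 with p-toluenesulfonyl azide (MeCN, rt) should give 17 by the enamine–sulfonyl azide cycloaddition and cycloreversion of the triazoline, which splits off N,N-dimethyl-N'-tosylformamidine.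

3. Step 7. The Mitsunobu reaction may be sluggish at the hindered, hydrogen-bonded phenol, so that the activated benzylic alcohol alkylates the reduced azodicarboxylate instead. The fallback sets out from alcohol 6 and phenol 14 and comes back at 15; it uses a Williamson etherification. Alcohol 6 would be converted with PBr3 (Et2O, 0 °C) into 6-(bromomethyl)-2,2-dimethylchroman F5, used at once. Alkylation of 14 with F5 (K2CO3, acetone, rt to 45 °C, anhydrous) should give 15.

**Further compounds**

F1 | step 9 | (E)-3-(dimethylamino)-1-[2-hydroxy-3-(3-methylbut-2-en-1-yl)-4,6-bis(triisopropylsilyloxy)phenyl]prop-2-en-1-one | CN(C)/C=C/C(=O)c1c(O)c(CC=C(C)C)c(O[Si](C(C)C)(C(C)C)C(C)C)cc1O[Si](C(C)C)(C(C)C)C(C)C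
F2 | step 9 | 8-(3-methylbut-2-en-1-yl)-5,7-bis(triisopropylsilyloxy)-4H-chromen-4-one | O=c1ccoc2c(CC=C(C)C)c(O[Si](C(C)C)(C(C)C)C(C)C)cc(O[Si](C(C)C)(C(C)C)C(C)C)c12
F3 | step 9 | (2,2-dimethylchroman-6-yl)boronic acid | OB(O)c1ccc2c(c1)CCC(C)(C)O2
F4 | step 8 | (E)-3-(dimethylamino)-1-{2-[(2,2-dimethylchroman-6-yl)methoxy]-3-(3-methylbut-2-en-1-yl)-4,6-bis(triisopropylsilyloxy)phenyl}prop-2-en-1-one | CN(C)/C=C/C(=O)c1c(OCc2ccc3c(c2)CCC(C)(C)O3)c(CC=C(C)C)c(O[Si](C(C)C)(C(C)C)C(C)C)cc1O[Si](C(C)C)(C(C)C)C(C)C
F5 | step 7 | 6-(bromomethyl)-2,2-dimethylchroman | BrCc1ccc2c(c1)CCC(C)(C)O2
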